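**Retrosynthetic overview**
- Final disconnection at the C4'–C5' bond of the side chain (C(Me)=CH–CH2): Negishi sp2–sp3 coupling of a C14 alkenyl iodide carrying the cyclohexenone (13) with a C11 alkylzinc carrying the butenolide (from 21).
- 13 comes from cyclohex-2-enone: a 2-alkyl enone, asymmetric conjugate methylation, then enolate methylation anti to the new methyl (sets C5 and then C4), then dehydrogenation, MeLi addition and oxidative 1,3-carbonyl transposition; the (E)-iodoalkene comes from alkyne carboalumination.
- 21 comes from but-3-yn-1-ol: carboalumination and oxirane opening give the (E)-trisubstituted olefin; the butenolide is attached by Negishi coupling with 4-bromofuran-2(5H)-one.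
- No ring is built de novo: the carbocycle is carried from cyclohex-2-enone and functionalised first; the butenolide enters intact in the other branch.

**Assumptions**
- The SMILES decodes to (4R,5R) with the C4 and C5 methyls trans (side chain cis to the C5 methyl) and both chain olefins E.
- In step 5 the ligand enantiomer is the one that gives the 3R adduct. I assume the 2-alkyl enone follows the usual facial sense of cyclohexenone; if not, the antipodal ligand is used. The absolute sense should be checked at ketone 8.

---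

**Ring-bearing fragment**

**Step 1**
Reactants: 1, cyclohex-2-en-1-one
Product: 2, 2-iodocyclohex-2-en-1-one
Conditions: I2, pyridine, CH2Cl2, 0 °C → rt
Reagents that add atoms: iodine, II
Why: α-Iodination of an enone by pyridine conjugate addition, enolate iodination and elimination (Johnson iodination).

**Step 2**
Reactants: 3, but-3-yn-1-ol
Product: 4, 4-(trimethylsilyl)but-3-yn-1-ol
Conditions: n-BuLi (2.1 equiv), THF, −78 °C; TMSCl (2.2 equiv), → rt; then 1 M HCl
Reagents that add atoms: TMSCl, C[Si](C)(C)Cl
Why: Dianion bis-silylation followed by selective acidic cleavage of the O–Si bond leaves the C-silyl alkyne.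

**Step 3**
Reactants: 4
Product: 5, (4-iodobut-1-yn-1-yl)trimethylsilane
Conditions: I2, PPh3, imidazole, CH2Cl2, 0 °C → rt
Reagents that add atoms: iodine, II
Why: Appel-type iodination of a primary alcohol.

**Step 4**
Reactants: 5 and 2
Product: 6, 2-[4-(trimethylsilyl)but-3-yn-1-yl]cyclohex-2-en-1-one
Conditions: 5, Zn dust (activated), LiCl, THF, 40 °C; then 2, Pd2(dba)3 (2.5 mol%), P(2-furyl)3 (10 mol%), THF/NMP, rt
Reagents that add atoms: none
Why: Zinc insertion into the primary iodide, then Negishi sp3–sp2 coupling with the reactive α-iodoenone; alkylzinc halides do not add to the enone without copper.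

**Step 5**
Reactants: 6
Product: 7, (R)-trimethyl({3-methyl-2-[4-(trimethylsilyl)but-3-yn-1-yl]cyclohex-1-en-1-yl}oxy)silane
Conditions: Me3Al (1.5 equiv), CuTC (5 mol%), BINOL/bis(1-phenylethyl)amine phosphoramidite (10 mol%, enantiomer giving 3R), Et2O, −30 °C; then TMSOTf, THF, −30 → 0 °C; Et3N quench
Reagents that add atoms: trimethylaluminium, C[Al](C)C; TMSOTf, C[Si](C)(C)OS(=O)(=O)C(F)(F)F
Why: Cu-catalysed asymmetric conjugate addition, in which the ligand fixes the face of methyl delivery and sets the ring CH(Me) centre as R; the aluminium enolate is trapped regiospecifically as the silyl enol ether.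

**Step 6**
Reactants: 7
Product: 8, (2R,3R)-2,3-dimethyl-2-[4-(trimethylsilyl)but-3-yn-1-yl]cyclohexan-1-one
Conditions: MeLi (1.05 equiv), THF, 0 °C, 30 min; then HMPA, MeI (5 equiv), −78 → −20 °C
Reagents that add atoms: iodomethane, CI
Why: Regiospecific lithium enolate alkylation; MeI attacks axially, anti to the pseudoaxial C3 methyl, so the new quaternary centre has its methyl trans to the C3 methyl (2R).

**Step 7**
Reactants: 8
Product: 9, (5R,6R)-5,6-dimethyl-6-[4-(trimethylsilyl)but-3-yn-1-yl]cyclohex-2-en-1-one
Conditions: LDA, THF, −78 °C; TMSCl; then Pd(OAc)2 (1.1 equiv), MeCN, rt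
Reagents that add atoms: none
Why: Ito–Saegusa dehydrogenation; the ketone has only one enolisable side, so the regiochemistry is unambiguous and neither stereocentre is touched.

**Step 8**
Reactants: 9
Product: 10, (5R,6R)-1,5,6-trimethyl-6-[4-(trimethylsilyl)but-3-yn-1-yl]cyclohex-2-en-1-ol (C1 epimers, inconsequential)
Conditions: MeLi, CeCl3, THF, −78 °C
Reagents that add atoms: methyllithium, [Li]C
Why: Organocerium 1,2-addition to a hindered enone without enolisation; the C-silyl alkyne survives at −78 °C.

**Step 9**
Reactants: 10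
Product: 11, (5R,6R)-6-(but-3-yn-1-yl)-1,5,6-trimethylcyclohex-2-en-1-ol
Conditions: K2CO3, MeOH, rt
Reagents that add atoms: none
Why: Mild protodesilylation of the alkynylsilane; the tertiary allylic alcohol is stable to base.

**Step 10**
Reactants: 11
Product: 12, (5R,6R)-6-[(3E)-4-iodo-3-methylbut-3-en-1-yl]-1,5,6-trimethylcyclohex-2-en-1-ol
Conditions: Me3Al (4 equiv), Cp2ZrCl2 (0.3 equiv), CH2Cl2, 0 °C → rt; then I2, THF, −30 → 0 °C
Reagents that add atoms: trimethylaluminium, C[Al](C)C; iodine, II
Why: Negishi Zr-catalysed carboalumination (syn Me–Al addition, Al terminal) and iodinolysis with retention give the (E)-iodoalkene; no carbonyl is present and the alcohol is masked in situ as its aluminium alkoxide.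

**Step 11**
Reactants: 12
Product: 13, (4R,5R)-4-[(3E)-4-iodo-3-methylbut-3-en-1-yl]-3,4,5-trimethylcyclohex-2-en-1-one
Conditions: PCC (3 equiv), 4 Å MS, CH2Cl2, rt
Reagents that add atoms: none
Why: Babler–Dauben oxidative 1,3-transposition (chromate ester [3,3] shift, then oxidation) moves the oxygen to give the 3-methyl enone; both C1 epimers converge.

**Butenolide fragment**

**Step 12**
Reactants: 3, but-3-yn-1-ol
Product: 14, (but-3-yn-1-yloxy)(tert-butyl)dimethylsilane
Conditions: TBSCl, imidazole, DMF, rt
Reagents that add atoms: TBSCl, CC(C)(C)[Si](C)(C)Cl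
Why: Standard silyl protection of the primary alcohol.

**Step 13**
Reactants: 14 and 15, oxirane
Product: 16, (3E)-6-[(tert-butyldimethylsilyl)oxy]-4-methylhex-3-en-1-ol
Conditions: Me3Al (2.5 equiv), Cp2ZrCl2 (0.25 equiv), CH2Cl2, 0 °C → rt; remove volatiles; n-BuLi, hexane/THF, −78 → 0 °C; oxirane, 0 °C → rt
Reagents that add atoms: trimethylaluminium, C[Al](C)C
Why: Zr-catalysed carboalumination gives the (E)-alkenylalane, whose butyl ate complex opens oxirane with retention, fixing the E trisubstituted olefin.

**Step 14**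
Reactants: 16
Product: 17, tert-butyl{[(3E)-6-iodo-3-methylhex-3-en-1-yl]oxy}dimethylsilane
Conditions: I2, PPh3, imidazole, CH2Cl2, 0 °C
Reagents that add atoms: iodine, II
Why: Appel-type iodination; the silyl ether and olefin are unaffected.

**Step 15**
Reactants: 17 and 18, 4-bromofuran-2(5H)-one
Product: 19, 4-[(3E)-6-[(tert-butyldimethylsilyl)oxy]-4-methylhex-3-en-1-yl]furan-2(5H)-one
Conditions: 17, Zn dust, LiCl, THF, 40 °C; then 18, Pd(PPh3)4 (5 mol%), THF, rt
Reagents that add atoms: none
Why: Negishi coupling of a primary alkylzinc iodide with a β-bromo-enoate, a very reactive electrophile; the weakly basic zinc reagent leaves the lactone intact.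

**Step 16**
Reactants: 19
Product: 20, 4-[(3E)-6-hydroxy-4-methylhex-3-en-1-yl]furan-2(5H)-one
Conditions: HF·pyridine, THF/pyridine, 0 °C → rt
Reagents that add atoms: none
Why: Acidic fluoride desilylation avoids the basic conditions that could isomerise or open the butenolide.

**Step 17**
Reactants: 20
Product: 21, 4-[(3E)-6-iodo-4-methylhex-3-en-1-yl]furan-2(5H)-one
Conditions: I2, PPh3, imidazole, CH2Cl2, 0 °C
Reagents that add atoms: iodine, II
Why: Neutral Appel-type iodination, compatible with the butenolide.

**Fragment union**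

**Step 18**
Reactants: 21 and 13
Product: 22, cyclolinteinone, (4R,5R)-4-[(3E,7E)-3,7-dimethyl-10-(5-oxo-2,5-dihydrofuran-3-yl)deca-3,7-dien-1-yl]-3,4,5-trimethylcyclohex-2-en-1-one
Conditions: 21, Zn dust, LiCl, THF, 40 °C; then 13, PdCl2(dppf) (5 mol%), THF/NMP, 40 °C
Reagents that add atoms: none
Why: Negishi sp3–sp2 coupling joins C5' to C4' with retention of the (E)-alkenyl iodide geometry; the enone and butenolide tolerate alkylzinc halides, and no stereocentre is involved.

---

**Compound list**
1 | cyclohex-2-en-1-one | O=C1C=CCCC1 | starting material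
2 | 2-iodocyclohex-2-en-1-one | O=C1CCCC=C1I | intermediate
3 | but-3-yn-1-ol | C#CCCO | starting material
4 | 4-(trimethylsilyl)but-3-yn-1-ol | C[Si](C)(C)C#CCCO | intermediate
5 | (4-iodobut-1-yn-1-yl)trimethylsilane | C[Si](C)(C)C#CCCI | intermediate
6 | 2-[4-(trimethylsilyl)but-3-yn-1-yl]cyclohex-2-en-1-one | O=C1CCCC=C1CCC#C[Si](C)(C)C | intermediate
7 | (R)-silyl enol ether of the conjugate adduct | C[Si](C)(C)OC1=C(CCC#C[Si](C)(C)C)[C@H](C)CCC1 | intermediate
8 | (2R,3R)-2,3-dimethyl-2-[4-(trimethylsilyl)but-3-yn-1-yl]cyclohexan-1-one | O=C1CCC[C@@H](C)[C@@]1(C)CCC#C[Si](C)(C)C | intermediate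
9 | (5R,6R)-5,6-dimethyl-6-[4-(trimethylsilyl)but-3-yn-1-yl]cyclohex-2-en-1-one | O=C1C=CC[C@@H](C)[C@@]1(C)CCC#C[Si](C)(C)C | intermediate
10 | (5R,6R)-1,5,6-trimethyl-6-[4-(trimethylsilyl)but-3-yn-1-yl]cyclohex-2-en-1-ol (C1 epimers) | CC1(O)C=CC[C@@H](C)[C@@]1(C)CCC#C[Si](C)(C)C | intermediate
11 | (5R,6R)-6-(but-3-yn-1-yl)-1,5,6-trimethylcyclohex-2-en-1-ol | CC1(O)C=CC[C@@H](C)[C@@]1(C)CCC#C | intermediate
12 | (5R,6R)-6-[(3E)-4-iodo-3-methylbut-3-en-1-yl]-1,5,6-trimethylcyclohex-2-en-1-ol | CC1(O)C=CC[C@@H](C)[C@@]1(C)CC/C(C)=C/I | intermediate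
13 | (4R,5R)-4-[(3E)-4-iodo-3-methylbut-3-en-1-yl]-3,4,5-trimethylcyclohex-2-en-1-one | CC1=CC(=O)C[C@@H](C)[C@@]1(C)CC/C(C)=C/I | intermediate
14 | (but-3-yn-1-yloxy)(tert-butyl)dimethylsilane | C#CCCO[Si](C)(C)C(C)(C)C | intermediate
15 | oxirane | C1CO1 | starting material
16 | (3E)-6-[(tert-butyldimethylsilyl)oxy]-4-methylhex-3-en-1-ol | OCC/C=C(\C)CCO[Si](C)(C)C(C)(C)C | intermediate
17 | tert-butyl{[(3E)-6-iodo-3-methylhex-3-en-1-yl]oxy}dimethylsilane | ICC/C=C(\C)CCO[Si](C)(C)C(C)(C)C | intermediate
18 | 4-bromofuran-2(5H)-one | O=C1OCC(Br)=C1 | starting material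
19 | 4-[(3E)-6-[(tert-butyldimethylsilyl)oxy]-4-methylhex-3-en-1-yl]furan-2(5H)-one | O=C1OCC(CC/C=C(\C)CCO[Si](C)(C)C(C)(C)C)=C1 | intermediate
20 | 4-[(3E)-6-hydroxy-4-methylhex-3-en-1-yl]furan-2(5H)-one | O=C1OCC(CC/C=C(\C)CCO)=C1 | intermediate
21 | 4-[(3E)-6-iodo-4-methylhex-3-en-1-yl]furan-2(5H)-one | O=C1OCC(CC/C=C(\C)CCI)=C1 | intermediate
22 | cyclolinteinone | CC1=CC(=O)C[C@@H](C)[C@@]1(C)CC/C(C)=C/CC/C(C)=C/CCC1=CC(=O)OC1 | target

**Totals**
- Total steps: 18.
- Longest linear sequence: 11 (steps 2–11 from but-3-yn-1-ol, then step 18). The butenolide branch is 7 steps including the coupling.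

**Three steps most likely to fail, with fallbacks**
1. Steps 5–6 (ee of the conjugate methylation on a 2-alkyl enone, and dr of the anti methylation). Fallback: a chiral-pool entry. (R)-3-Methylcyclohexanone is converted to (R)-5-methylcyclohex-2-enone, which is α′-alkylated twice, each time anti to the ring methyl: first with an allyl unit (later homologated to the butynyl chain), then with MeI. This reaches the enone 9 series without asymmetric catalysis.
2. Step 10 (carboalumination next to a free tertiary allylic alcohol, which could ionise or be methylated). Fallback: move the fragment junction to C2'–C3'. The ring piece becomes a 4-(2-iodoethyl) enone used as the alkylzinc, and the chain piece carries an (E)-2-iodo-2-alkene made by hydrozirconation–iodination of a 2-alkyne, so no carbometalation is run on a ring-bearing intermediate.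
3. Step 18 (zinc insertion next to the lactone, β-hydride elimination or homocoupling in the final Negishi). Fallback: couple 13 with the zinc reagent from the lactone-free iodide 17, then desilylate, iodinate and attach the butenolide last by Negishi coupling with 18.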